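**Structural features**

The target is a monocyclic cyclohexene. The ring is numbered here C1 (OMe), C2=C3 (C3 carries the exocyclic C7H2OBz), C4 (OH), C5 (OBz), C6 (OH); α is the face of the C1 methoxy group, β the opposite face, and all compound names below use these locants. C4, C5, C6 and C1 form an unbroken chain of four oxygen-bearing stereocentres (all R): the C4 and C5 oxygens are cis (β), the C5 and C6 oxygens trans, and the C6 and C1 oxygens cis (α). The seven carbons are those of a 2,5-dioxygenated benzyl alcohol, so the skeleton is trivial; the real difficulty is to set absolute configuration on a flat achiral ring and to tell four secondary oxygens apart (one methyl ether, one benzoate, two free hydroxyls). Fragile points are the C5 benzoate, which sits between two free hydroxyls and can migrate, the allylic ether at C1, the allylic carbinol at C4, and the readiness of such a hydrated arene to aromatise under strong acid or base. The key step exploits two features: the C1 and C4 oxygens are para, which maps the ring onto a p-quinone monoketal (C1 ketone, C4 ketal), and the trans C5/C6 diol maps onto an oxirane across C5=C6 that is later opened with inversion at C5. C7 on C3 shields the second enone from conjugate addition, and its free hydroxyl can anchor a chiral sodium tartrate–peroxide aggregate.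

**Logic of the disconnections**

20 ⇒ 19. The acyl C–O bond at O5 is cut and the benzoyl group is placed on O4. A cis hydroxy ester pair at C4/C5 is what an orthoacid collapse delivers, and that collapse puts the ester on the pseudoaxial oxygen (O4) first. The gain is that the last operation becomes a stereochemically neutral isomerisation. The forward step must move the ester only across the cis O4/O5 pair and must favour the equatorial O5 position.

19 ⇒ 16 (through 18 and 17). The C5–O bond is cut; that oxygen returns to the carbonyl of the C4 ester, and C5 is reconnected to the C6 oxygen as an oxirane. One intramolecular event then creates the cis C4/C5 and trans C5/C6 relationships, and the remaining oxygen comes from water. Three contiguous carbinols reduce to one ester and one oxirane. The demand is that the C4 ester stands anti to the oxirane, so that its carbonyl oxygen reaches C5 from the β face through a five-membered transition state.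

16 ⇒ 14 + 15. The C4–O ester bond is cut with inversion at C4. Hydride reduction next to an α oxirane gives the cis alcohol, so the anti ester has to come from a displacement. The C4 stereocentre reduces to what a simple reduction provides, and the acyl unit reduces to 15. The forward step must be a clean SN2 reaction at a hindered secondary allylic carbon, without SN2′ attack at C2.

14 ⇒ 13 ⇒ 12. The C4–H bond is cut (alcohol to ketone), then the ketone is returned to its dimethyl ketal (two C4–OMe bonds). The ketal is the latent carbonyl that has kept C4 distinct from C1. This removes the C4 stereocentre. The demands are hydride delivery anti to the oxirane and a ketal hydrolysis that spares the oxirane and the C1 ether.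

12 ⇒ 10 + 11 ⇒ 9. The O–CH3 bond at C1 and then the C1–H bond are cut. While C4 is still a ketal, the C1 carbinol is the only hydroxyl in the molecule, so its methylation needs no selectivity. The C1 stereocentre disappears and the ring returns to an epoxy enone. The demands are 1,2-reduction with hydride anti to the oxirane (O1 cis to O6) and a non-basic methylation that spares the ester.

9 ⇒ 7 + 8. The ester bond at O7 is cut. The ester is introduced only after the epoxidation, because the free C7 hydroxyl is wanted as an anchor in that step and an ester would be exposed there to a sodium peroxide and sodium alkoxides. The step count is unchanged by this order. The forward step is an ordinary acylation of the only hydroxyl present.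

7 ⇒ 4 + 5 (through 6). Both C–O bonds of the oxirane (C5–O and C6–O) are cut, which restores the C5=C6 bond of a planar, achiral dienone. This is the only point at which absolute configuration enters, and all stereocentres vanish. The forward step must choose C5=C6 over C2=C3 and one enantiotopic face over the other.

4 ⇒ 2 + 3. One C4–OMe bond is cut and the ring is rearomatised. The ring reduces to a benzene derivative. The forward step is an oxidative dearomatisation at the carbon para to the phenol. It is placed before any acylation, so that a benzylic alcohol never has to be acylated in the presence of a more acidic phenol.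

2 ⇒ 1. The C7–H bond is cut (alcohol to aldehyde), which reaches a commercial aldehyde. The forward step is a chemoselective carbonyl reduction.

**Other disconnections considered**

Alternative 1: The cut removes the C4–O and C5–O bonds and leads back to a simple arene. In the forward sense, whole cells expressing toluene dioxygenase would add O2 across one π-bond of bromobenzene A1 and give the cis-dienediol A2. Both new oxygens lie on the β face at C4 and C5, and the bromine marks C3 for later attachment of C7 (for example by carbonylation with Pd(PPh3)4, zerovalent palladium).
- In its favour: two stereocentres of the correct absolute sense come from one fermentation step on a commodity chemical; the cis C4/C5 pair needs no inversion; osmylation with OsO4 anti to a protected 4,5-diol would place the C1 and C6 oxygens on the α face as required.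
- Against it here: the route ends with two cis-diol pairs, four secondary hydroxyls of similar reactivity, of which only O1 may be methylated and only O5 benzoylated. A2 has no counterpart of the ketone/ketal pair that separates C1 from C4 in the chosen plan, it tends to dimerise, and fermentation equipment is needed.
- Structure: the alternative matches both cis pairs of the target directly and is the better plan on that point, because the chosen route must invert C4 and C5. It is also the better on absolute stereocontrol, since an enzyme replaces a stoichiometric chiral additive whose sense has to be checked.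
- Mechanism: an enzymatic arene dihydroxylation stands against a two-electron conjugate addition and ring closure. Neither is intrinsically more reliable, but only the chosen route carries built-in regiochemical information for the four oxygens.
- Step economy: about equal; the early lead of the enzymatic route would probably be used up by protecting-group steps.

Alternative 2: The cut is the C4–C5 bond, which opens the ring to an acyclic chain. In the forward sense SmI2 (divalent samarium) would reduce the C4 enal carbonyl and the C5 aldehyde of the (Z)-dialdehyde A3 to ketyls and couple them. This would close the six-membered ring and give the cis-4,5-diol A4 with the C1 methoxy group and silyl ethers at O6 and O7.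
- In its favour: the ring and two stereocentres are made in one step; the cis diol should arise directly on a samarium chelate, anti to the C6 oxygen; the C1 methyl ether is present from the start. On these two points (no inversion at C4 or C5, no late methylation) it is better than the chosen plan.
- Against it here: A3 needs a (Z)-trisubstituted enal and two preset stereocentres (C1, C6) from a chiral-pool building block. It is both a γ-alkoxy enal and an α-silyloxy aldehyde, hence prone to double-bond isomerisation, β-elimination and epimerisation. The enal ketyl is an allylic radical anion that can react at C2 or be over-reduced.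
- Structure: after ring closure the problem of benzoylating O5 and not O4 remains, so the two plans are equal there; two silyl ethers must also be exchanged.
- Mechanism: a single-electron reductive coupling with stereocontrol relayed from existing centres replaces a reagent-controlled epoxidation; this is an advantage only if those centres are cheap to make.
- Step economy: clearly longer, because the acyclic precursor needs more steps than the whole aromatic route.

Alternative 3: The cut removes the C3–C4 and C5–C6 bonds and divides the ring into a diene and a two-carbon dienophile. In the forward sense a Cu(OTf)2–bis(oxazoline) complex (divalent copper) would bind the ester and lactone carbonyls of the 3-carbomethoxy-2-pyrone A5. It would catalyse the inverse-electron-demand Diels–Alder reaction with the electron-rich 2,2-dimethyl-1,3-dioxole A6 and give the endo bicyclic lactone A7, with the C4/C5 acetonide, the lactone oxygen on C6 and a C1=C2 double bond.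
- In its favour: it is the only plan that is catalytic in the chiral controller; it forms two C–C bonds and fixes C4, C5 and C6 in their final configuration in one step; the carbon that becomes C7 is already on C3. In bonds and stereocentres per step it is better than the chosen key step, which sets two centres of which one is later inverted.
- Against it here: A7 has one carbon too many (the lactone carbonyl must be excised), C1 carries no oxygen, and the double bond lies at C1=C2, so an oxidative allylic transposition is needed. The ester must be reduced, and the differentiation of O1 from O6 and of O5 from O4 returns in full. A6 is volatile and not a stock chemical.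
- Mechanism: a Lewis-acid-catalysed cycloaddition with two-point binding stands against a stoichiometric tartrate-mediated conjugate epoxidation; in principle the cycloaddition is the more atom-economical way to introduce chirality.
- Step economy: longer, because the adduct is further from the substitution pattern of the target than the epoxy enone of the chosen route.

Key step: step 3

Assumption: D-(−)-diisopropyl tartrate is taken to favour the (5R,6S) oxirane 7; the sense of induction must be confirmed on this substrate, and the equally commercial L-(+) ester is used if it is the opposite.

Step 1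
Reactants: 1 5-hydroxy-2-methoxybenzaldehyde
Product: 2 3-(hydroxymethyl)-4-methoxyphenol
Conditions: NaBH4, MeOH, 0 °C
Reagents that add atoms: none
Why: Chemoselective borohydride reduction of the aldehyde; the phenol is at most deprotonated and returns on work-up, and no stereocentre is formed.

Step 2
Reactants: 2 3-(hydroxymethyl)-4-methoxyphenol; 3 methanol
Product: 4 3-(hydroxymethyl)-4,4-dimethoxycyclohexa-2,5-dien-1-one
Conditions: PhI(OAc)2, MeOH, 0 °C
Reagents that add atoms: methanol (3), CO
Why: Oxidative dearomatisation of a 4-methoxyphenol with PhI(OAc)2 (trivalent iodine): two-electron oxidation makes C4 electrophilic and methanol adds there to give the achiral p-quinone monoketal. The primary alcohol is not oxidised and is afterwards the only hydroxyl, so no chemoselective acylation against a phenol is ever needed.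

Step 3
Reactants: 4 3-(hydroxymethyl)-4,4-dimethoxycyclohexa-2,5-dien-1-one; 5 triphenylmethyl hydroperoxide
Product: 7 (5R,6S)-5,6-epoxy-3-(hydroxymethyl)-4,4-dimethoxycyclohex-2-en-1-one, via sodium peroxy enolate 6 (not isolated)
Conditions: Ph3COOH, NaN(SiMe3)2, D-(−)-diisopropyl tartrate, 4 Å molecular sieves, PhMe, −65 °C; then aq. NH4Cl
Reagents that add atoms: triphenylmethyl hydroperoxide (5), OOC(c1ccccc1)(c1ccccc1)c1ccccc1
Why: Ph3COOH and NaN(SiMe3)2 give Ph3COONa, which adds in conjugate fashion to C5, the unsubstituted β-carbon of the C1 ketone, to form enolate 6; the enolate carbon C6 then attacks the inner peroxide oxygen and expels trityloxide, so the C5–O and C6–O bonds are made in sequence (Weitz–Scheffer mechanism). The closure is a 3-exo-tet displacement at oxygen and gives the only new ring, a cis-fused oxirane on the α face. The closest known reaction type is the tartrate-mediated asymmetric nucleophilic epoxidation of hydroxymethyl-substituted p-quinone monoketals, which is this substrate class. C5 is set in the addition step by the chiral sodium tartrate aggregate: the C7 alkoxide, the tartrate diolate and the peroxide are expected to share sodium ions, so that the peroxide is delivered across C4 to one enantiotopic face of the flat dienone; C6 follows from C5 because the three-membered ring can only close on the same face. The step needs site selectivity and enantioface selectivity: the first is secured by C7, which makes C3 a disubstituted, shielded β-carbon that the bulky trityl peroxide should avoid, the second by the tartrate together with the free C7 hydroxyl. For that reason, and because no ester should meet the sodium peroxide, the benzoate is put on only in step 4. This step fixes the absolute configuration of the route: the C6–O bond is kept to the target and C5 is later inverted under the control of C4.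

Step 4
Reactants: 7 (5R,6S)-5,6-epoxy-3-(hydroxymethyl)-4,4-dimethoxycyclohex-2-en-1-one; 8 benzoyl chloride
Product: 9 (5R,6S)-3-(benzoyloxymethyl)-5,6-epoxy-4,4-dimethoxycyclohex-2-en-1-one
Conditions: BzCl, pyridine, DMAP (cat.), CH2Cl2, 0 °C
Reagents that add atoms: benzoyl chloride (8), O=C(Cl)c1ccccc1
Why: Acyl-transfer esterification of a primary allylic alcohol, the only hydroxyl present; the epoxy ketone and the ketal tolerate pyridine at 0 °C and no stereocentre is touched.

Step 5
Reactants: 9 (5R,6S)-3-(benzoyloxymethyl)-5,6-epoxy-4,4-dimethoxycyclohex-2-en-1-one
Product: 10 (1R,5R,6R)-3-(benzoyloxymethyl)-5,6-epoxy-4,4-dimethoxycyclohex-2-en-1-ol (1α-OH, cis to the oxirane)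
Conditions: NaBH4, CeCl3·7H2O, MeOH, −78 °C
Reagents that add atoms: none
Why: Luche 1,2-reduction: the hard alkoxyborohydride attacks the C1 carbonyl, not the blocked β-carbon C3, and should approach from the β face, anti to the adjacent C6–O bond of the oxirane on a nearly planar ring, which places the new hydroxyl α and cis to the oxirane. The benzoate is inert at −78 °C.

Step 6
Reactants: 10 (1R,5R,6R)-3-(benzoyloxymethyl)-5,6-epoxy-4,4-dimethoxycyclohex-2-en-1-ol; 11 methyl iodide
Product: 12 (1R,5R,6R)-3-(benzoyloxymethyl)-5,6-epoxy-1,4,4-trimethoxycyclohex-2-ene
Conditions: MeI, Ag2O, 4 Å molecular sieves, MeCN, 40 °C, dark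
Reagents that add atoms: methyl iodide (11), CI
Why: Purdie methylation: Ag2O activates MeI without generating a free alkoxide, so the C7 benzoate is neither cleaved nor transferred, and a Payne rearrangement is geometrically excluded because O1 is cis to the oxirane. C1 is the only hydroxyl while C4 is still a ketal, so no selectivity is needed.

Step 7
Reactants: 12 (1R,5R,6R)-3-(benzoyloxymethyl)-5,6-epoxy-1,4,4-trimethoxycyclohex-2-ene
Product: 13 (1R,5R,6R)-3-(benzoyloxymethyl)-5,6-epoxy-1-methoxycyclohex-2-en-4-one
Conditions: TsOH·H2O (cat.), acetone/H2O, 0 °C → rt
Reagents that add atoms: water, O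
Why: Acid-catalysed hydrolysis of an allylic dimethyl ketal through the C4 oxocarbenium ion, which the C2=C3 bond stabilises; the oxirane, flanked by two electron-poor carbons, and the C1 ether should resist dilute acid, and no stereocentre changes.

Step 8
Reactants: 13 (1R,5R,6R)-3-(benzoyloxymethyl)-5,6-epoxy-1-methoxycyclohex-2-en-4-one
Product: 14 (1R,4S,5S,6R)-3-(benzoyloxymethyl)-5,6-epoxy-1-methoxycyclohex-2-en-4-ol (4α-OH, all-cis)
Conditions: NaBH4, CeCl3·7H2O, MeOH, −78 °C
Reagents that add atoms: none
Why: Luche reduction of the enone carbonyl: hydride should again enter from the β face, anti to the oxirane C5–O bond and away from all α substituents, to give the 4α alcohol; this is the epimer opposite to the target at C4 and is inverted in step 9.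

Step 9
Reactants: 14 (1R,4S,5S,6R)-3-(benzoyloxymethyl)-5,6-epoxy-1-methoxycyclohex-2-en-4-ol; 15 benzoic acid
Product: 16 (1R,4R,5S,6R)-4-benzoyloxy-3-(benzoyloxymethyl)-5,6-epoxy-1-methoxycyclohex-2-ene (4β-OBz, anti to the oxirane)
Conditions: PhCO2H, PPh3, DIAD, PhMe, 0 °C → rt
Reagents that add atoms: benzoic acid (15), OC(=O)c1ccccc1
Why: Mitsunobu esterification: the C4 oxygen is turned into a phosphorus-bound leaving group and benzoate displaces it by SN2 from the unhindered β face, which inverts C4. The same operation installs the ester, anti to the oxirane, that delivers oxygen to C5 in step 10.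

Step 10
Reactants: 16 (1R,4R,5S,6R)-4-benzoyloxy-3-(benzoyloxymethyl)-5,6-epoxy-1-methoxycyclohex-2-ene
Product: 19 (1R,4R,5S,6S)-4-benzoyloxy-3-(benzoyloxymethyl)-1-methoxycyclohex-2-ene-5,6-diol, via acyloxonium zwitterion 17 (not isolated), via hemiorthoester 18 (not isolated)
Conditions: BF3·OEt2, CH2Cl2, −30 → 0 °C; then THF/H2O; aq. NaHCO3
Reagents that add atoms: water, O
Why: Anchimerically assisted oxirane opening: BF3 activates the oxirane and the carbonyl oxygen of the anti C4 benzoate attacks C5 from the β face (5-exo, inversion at C5) to give acyloxonium ion 17; water adds to give orthoacid 18, which collapses to a cis hydroxy ester. C6 keeps its oxirane oxygen (α), so C4/C5 cis and C5/C6 trans are fixed. The collapse is expected to favour the pseudoaxial C4 ester 19, with 20 as the minor partner, and the two are taken on together.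

Step 11
Reactants: 19 (1R,4R,5S,6S)-4-benzoyloxy-3-(benzoyloxymethyl)-1-methoxycyclohex-2-ene-5,6-diol
Product: 20 (1R,4R,5R,6R)-5-benzoyloxy-3-(benzoyloxymethyl)-1-methoxycyclohex-2-ene-4,6-diol (target)
Conditions: DBU (cat.), MeCN, 0 °C → rt
Reagents that add atoms: none
Why: Base-catalysed 1,2-acyl migration between cis-vicinal oxygens through an orthoacid-type intermediate: under equilibrating conditions the benzoyl group should move from the crowded pseudoaxial allylic O4 to the equatorial O5. Migration across the trans O5/O6 pair or away from the primary O7 is much slower, so the reaction is stopped at the O4/O5 equilibrium; no stereocentre is touched.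

**Compound list**

1 | 5-hydroxy-2-methoxybenzaldehyde | COc1ccc(O)cc1C=O | starting material
2 | 3-(hydroxymethyl)-4-methoxyphenol | COc1ccc(O)cc1CO | intermediate
3 | methanol | CO | starting material
4 | 3-(hydroxymethyl)-4,4-dimethoxycyclohexa-2,5-dien-1-one | COC1(OC)C=CC(=O)C=C1CO | intermediate
5 | triphenylmethyl (trityl) hydroperoxide | OOC(c1ccccc1)(c1ccccc1)c1ccccc1 | starting material
6 | sodium (5R)-3-(hydroxymethyl)-4,4-dimethoxy-5-(triphenylmethylperoxy)cyclohexa-1(6),2-dien-1-olate (peroxide on the α face) | COC1(OC)[C@H](OOC(c2ccccc2)(c2ccccc2)c2ccccc2)C=C([O-])C=C1CO.[Na+] | intermediate (not isolated)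
7 | (5R,6S)-5,6-epoxy-3-(hydroxymethyl)-4,4-dimethoxycyclohex-2-en-1-one (α oxirane) | COC1(OC)[C@@H]2O[C@@H]2C(=O)C=C1CO | intermediate
8 | benzoyl chloride | O=C(Cl)c1ccccc1 | starting material
9 | (5R,6S)-3-(benzoyloxymethyl)-5,6-epoxy-4,4-dimethoxycyclohex-2-en-1-one | COC1(OC)[C@@H]2O[C@@H]2C(=O)C=C1COC(=O)c1ccccc1 | intermediate
10 | (1R,5R,6R)-3-(benzoyloxymethyl)-5,6-epoxy-4,4-dimethoxycyclohex-2-en-1-ol (1α-OH) | O[C@@H]1C=C(COC(=O)c2ccccc2)C(OC)(OC)[C@@H]3O[C@H]13 | intermediate
11 | methyl iodide | CI | starting material
12 | (1R,5R,6R)-3-(benzoyloxymethyl)-5,6-epoxy-1,4,4-trimethoxycyclohex-2-ene | CO[C@@H]1C=C(COC(=O)c2ccccc2)C(OC)(OC)[C@@H]3O[C@H]13 | intermediate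
13 | (1R,5R,6R)-3-(benzoyloxymethyl)-5,6-epoxy-1-methoxycyclohex-2-en-4-one | CO[C@@H]1C=C(COC(=O)c2ccccc2)C(=O)[C@@H]3O[C@H]13 | intermediate
14 | (1R,4S,5S,6R)-3-(benzoyloxymethyl)-5,6-epoxy-1-methoxycyclohex-2-en-4-ol (4α-OH) | CO[C@@H]1C=C(COC(=O)c2ccccc2)[C@H](O)[C@@H]3O[C@H]13 | intermediate
15 | benzoic acid | OC(=O)c1ccccc1 | starting material
16 | (1R,4R,5S,6R)-4-benzoyloxy-3-(benzoyloxymethyl)-5,6-epoxy-1-methoxycyclohex-2-ene (4β-OBz) | CO[C@@H]1C=C(COC(=O)c2ccccc2)[C@@H](OC(=O)c2ccccc2)[C@@H]3O[C@H]13 | intermediate
17 | acyloxonium zwitterion: 2-phenyl-1,3-dioxolan-2-ylium cis-fused through O4 and O5 (β face), C6 oxygen (α) bound to BF3 | CO[C@@H]1C=C(COC(=O)c2ccccc2)[C@H]3OC(c4ccccc4)=[O+][C@H]3[C@@H]1O[B-](F)(F)F | intermediate (not isolated)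
18 | hemiorthoester: 2-hydroxy-2-phenyl-1,3-dioxolane cis-fused through O4 and O5 (β face), 6α-OH, either configuration at the orthoester carbon | CO[C@@H]1C=C(COC(=O)c2ccccc2)[C@H]3OC(O)(c4ccccc4)O[C@H]3[C@@H]1O | intermediate (not isolated)
19 | (1R,4R,5S,6S)-4-benzoyloxy-3-(benzoyloxymethyl)-1-methoxycyclohex-2-ene-5,6-diol (4β-OBz, 5β-OH, 6α-OH) | CO[C@@H]1C=C(COC(=O)c2ccccc2)[C@@H](OC(=O)c2ccccc2)[C@@H](O)[C@@H]1O | intermediate
20 | (1R,4R,5R,6R)-5-benzoyloxy-3-(benzoyloxymethyl)-1-methoxycyclohex-2-ene-4,6-diol (4β-OH, 5β-OBz, 6α-OH, 1α-OMe) | CO[C@@H]1C=C(COC(=O)c2ccccc2)[C@@H](O)[C@@H](OC(=O)c2ccccc2)[C@@H]1O | target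

**Step count and least certain steps**

Total: 11 steps. Longest linear sequence: 11 steps (1 to 20); the route is fully linear, and steps 10 and 11 can be run without isolating 19.

Step 3 (key step). The risk is weak or reversed enantioface discrimination if the sodium tartrate aggregate does not hold the substrate through its C7 alkoxide; conjugate addition at C3 or a second epoxidation with excess peroxide are lesser risks. The fallback replaces asymmetric induction by resolution; it sets out from 4 and comes back at 10. An achiral Weitz–Scheffer epoxidation (tBuOOH, DBU, CH2Cl2, 0 °C) would give the racemic oxirane F1. Benzoylation as in step 4 would give the racemic benzoate F2, and Luche reduction as in step 5 the racemic cis-epoxy alcohol F3. Lipase-catalysed transesterification (Candida antarctica lipase B, vinyl acetate, MTBE) would then acetylate one enantiomer, here taken to be the unwanted one, as acetate F4, leaving 10. Should the enzyme prefer the wanted enantiomer, its acetate is collected instead and deacetylated with the same lipase in methanol.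

Step 5. The risk is hydride delivery syn to the oxirane (poor facial selectivity), which would put O1 on the wrong face; conjugate reduction is less likely. The fallback corrects the centre by inversion; it sets out from 9 and comes back at 10. If reduction gives mainly the 1β epimer F5, a Mitsunobu reaction with chloroacetic acid (PPh3, DIAD, PhMe) would give the inverted chloroacetate F6, and selective methanolysis of this activated ester (Et3N, MeOH, 0 °C) should leave the C7 benzoate intact and give 10.

Step 9. The risk is SN2′ attack of benzoate at C2, or elimination, in place of direct displacement at the hindered C4. The fallback separates activation from displacement; it sets out from 14 and comes back at 16. The alcohol is converted into the α-mesylate F7 (MsCl, Et3N, CH2Cl2, −20 °C), which is displaced by a naked carboxylate (PhCO2Cs, 18-crown-6, PhMe, 60 °C) from the β face.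

Step 10. The risk is that Lewis-acid activation leads to ionisation at the allylic positions or to hydride-shift rearrangement of the oxirane faster than participation of the ester. The fallback uses base-mediated carbonate participation; it sets out from 16 and comes back at 20. Both benzoates are removed (K2CO3, MeOH, 0 °C) to give the trans-epoxy diol F8. Under Cs2CO3 and CO2 (1 atm) in DMF at 40 °C the C4 alkoxide is carboxylated, and the carbonate anion should open the oxirane at C5 from the β face to give the 4,5-cis cyclic carbonate F9; early saturation with CO2 keeps a Payne rearrangement in check. Methanolysis of the carbonate (K2CO3, MeOH) leads to the tetraol F10 of the fallback for step 11, and the tin-directed dibenzoylation described there reaches 20.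

Step 11. The risk is an unfavourable position of the O4/O5 acyl-migration equilibrium, or onward migration of the benzoyl group to O6. The fallback replaces equilibration by regioselective acylation; it sets out from 19 (or the 19/20 mixture) and comes back at 20. Methanolysis (K2CO3, MeOH) gives the tetraol F10. Bu2SnO (MeOH, reflux, then PhMe) converts the cis-4,5-diol into the dibutylstannylene acetal F11. BzCl (2 equiv) with Et3N at 0 °C should then acylate the primary O7 and the equatorial oxygen O5 of the tin acetal, as in the tin-mediated dibenzoylation of the primary hydroxyl and the equatorial oxygen of a cis-diol in hexopyranosides.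

**Further compounds**

F1 | step 3 | racemic 5,6-epoxy-3-(hydroxymethyl)-4,4-dimethoxycyclohex-2-en-1-one (racemate of 7, cis-fused oxirane) | COC1(OC)C2OC2C(=O)C=C1CO
F2 | step 3 | racemic 3-(benzoyloxymethyl)-5,6-epoxy-4,4-dimethoxycyclohex-2-en-1-one (racemate of 9) | COC1(OC)C2OC2C(=O)C=C1COC(=O)c1ccccc1
F3 | step 3 | racemic cis-epoxy alcohol (racemate of 10; relative configuration as drawn, one enantiomer shown) | O[C@@H]1C=C(COC(=O)c2ccccc2)C(OC)(OC)[C@@H]3O[C@H]13
F4 | step 3 | (1S,5S,6S)-1-acetoxy-3-(benzoyloxymethyl)-5,6-epoxy-4,4-dimethoxycyclohex-2-ene (acetate of the enantiomer of 10) | CC(=O)O[C@H]1C=C(COC(=O)c2ccccc2)C(OC)(OC)[C@H]3O[C@@H]13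
F5 | step 5 | (1S,5R,6R)-3-(benzoyloxymethyl)-5,6-epoxy-4,4-dimethoxycyclohex-2-en-1-ol (1β-OH, trans to the oxirane) | O[C@H]1C=C(COC(=O)c2ccccc2)C(OC)(OC)[C@@H]3O[C@H]13
F6 | step 5 | 1α-chloroacetate of 10 | O=C(CCl)O[C@@H]1C=C(COC(=O)c2ccccc2)C(OC)(OC)[C@@H]3O[C@H]13
F7 | step 9 | 4α-methanesulfonate of 14 | CO[C@@H]1C=C(COC(=O)c2ccccc2)[C@H](OS(C)(=O)=O)[C@@H]3O[C@H]13
F8 | step 10 | 5α,6α-epoxy-3-(hydroxymethyl)-1α-methoxycyclohex-2-en-4β-ol (trans-epoxy diol) | CO[C@@H]1C=C(CO)[C@@H](O)[C@@H]3O[C@H]13
F9 | step 10 | 4β,5β-cyclic carbonate of 3-(hydroxymethyl)-1α-methoxycyclohex-2-ene-4,5,6-triol, 6α-OH free | CO[C@@H]1C=C(CO)[C@H]3OC(=O)O[C@H]3[C@@H]1O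
F10 | step 11 | 3-(hydroxymethyl)-1α-methoxycyclohex-2-ene-4β,5β,6α-triol (tetraol) | CO[C@@H]1C=C(CO)[C@@H](O)[C@@H](O)[C@@H]1O
F11 | step 11 | 4,5-O-dibutylstannylene acetal of F10 | CO[C@@H]1C=C(CO)[C@H]2O[Sn](CCCC)(CCCC)O[C@H]2[C@@H]1O
A1 | alternative 1 | bromobenzene | Brc1ccccc1
A2 | alternative 1 | (1S,2S)-3-bromocyclohexa-3,5-diene-1,2-diol | BrC1=CC=C[C@H](O)[C@@H]1O
A3 | alternative 2 | (2R,3R,4Z)-2-(tert-butyldimethylsilyloxy)-5-[(tert-butyldimethylsilyloxy)methyl]-3-methoxyhex-4-enedial | O=C[C@H](O[Si](C)(C)C(C)(C)C)[C@H](OC)/C=C(/CO[Si](C)(C)C(C)(C)C)C=O
A4 | alternative 2 | cyclohexene cis-4,5-diol with C1 methoxy and silyl ethers at O6 and O7 | CO[C@@H]1C=C(CO[Si](C)(C)C(C)(C)C)[C@@H](O)[C@@H](O)[C@@H]1O[Si](C)(C)C(C)(C)C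
A5 | alternative 3 | methyl 2-oxo-2H-pyran-3-carboxylate | COC(=O)C1=CC=COC1=O
A6 | alternative 3 | 2,2-dimethyl-1,3-dioxole | CC1(C)OC=CO1
A7 | alternative 3 | endo bicyclic lactone adduct with C4,C5 acetonide and C1=C2 alkene | COC(=O)[C@@]12C=C[C@@H](OC1=O)[C@@H]3OC(C)(C)O[C@H]23
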